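**Plan**

- Retrosynthesis: the phenolic acetate, the C2 acetate and the C6 aryl ester are removed first; the C7=C8 enone is traced to a saturated C9 ketone, and C5–H/C6–O to a C5=C6 alkene.
- Enabling feature: the C9 ketone flanked by C8 (methyl) and C10 is an oxyallyl unit, and C7–C6–C5–C1 is a diene inside a 1-vinylcyclopentene (ring C1–C5) that already carries C2 and C4. The seven-membered ring is therefore cut at C7–C8 and C1–C10 by a (4+3) cycloaddition.
- The diene is cut at C5–C6 (Stille), C4–isopropyl (organocerium addition) and C1–CH3 (conjugate addition), back to (S)-4-silyloxycyclopentenone.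
- Forward: the five-membered ring is elaborated first (steps 1–6), the seven-membered ring closes in step 7, then C6 oxygenation, enone formation and acyl adjustment follow (steps 8–17).
- Stereochemistry: C2 comes from the starting enone; C4 from addition anti to the C2 silyloxy group; C1 from cycloaddition anti to that group; C5 and C6 from syn hydroboration on the α face; C8 is transient.

Key step: step 7

**Remarks**

- Numbering: C1 ring-fusion carbon with methyl, C2 CH–O, C3 CH2, C4 carbinol carbon with isopropyl, C5 ring-fusion CH, C6 CH–O, C7, C8 (methyl), C9 (C=O), C10. β is the face of the C1 methyl.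
- Bicyclic compounds are named on the daucane skeleton: 1,8-dimethyl-4-isopropylbicyclo[5.3.0]decane, five-membered ring C1–C5, seven-membered ring C1, C5–C10, with 1β-methyl and 4α-isopropyl throughout.
- Assumption: C8 is expected as an epimer mixture in 13–20. The 8α-methyl epimer is drawn for definiteness, and both epimers converge in step 14.
- Assumption: dibromide 5 is a diastereomer mixture at C2/C3 and is drawn without configuration there.

**Route**

Step 1
Reactants: 1 (S)-4-(tert-butyldimethylsilyloxy)cyclopent-2-en-1-one; 2 methylmagnesium bromide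
Product: 3 (3S,4S)-4-(tert-butyldimethylsilyloxy)-3-methyl-1-(trimethylsilyloxy)cyclopent-1-ene
Conditions: 2 (1.3 equiv), CuI (10 mol%), LiCl (20 mol%), TMSCl (2 equiv), THF, −78 → −40 °C; Et3N, pentane work-up
Reagents that add atoms: chlorotrimethylsilane, C[Si](C)(C)Cl
Why: Copper-catalysed conjugate addition of the Grignard reagent with in situ silyl trapping puts the methyl on C3 anti to the silyloxy group and fixes the enol ether regiochemistry for step 2, where the new C3 centre is erased.

Step 2
Reactants: 3 (3S,4S)-4-(tert-butyldimethylsilyloxy)-3-methyl-1-(trimethylsilyloxy)cyclopent-1-ene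
Product: 4 (S)-4-(tert-butyldimethylsilyloxy)-3-methylcyclopent-2-en-1-one
Conditions: Pd(OAc)2 (1.05 equiv), MeCN, rt
Reagents that add atoms: none
Why: Saegusa–Ito oxidation, in which the palladium enolate at C2 can only lose the C3 hydrogen, should give the 3-methyl enone without touching the silyloxy-bearing stereocentre.

Step 3
Reactants: 4 (S)-4-(tert-butyldimethylsilyloxy)-3-methylcyclopent-2-en-1-one
Product: 6 (S)-2-bromo-4-(tert-butyldimethylsilyloxy)-3-methylcyclopent-2-en-1-one, via 2,3-dibromo ketone 5 (not isolated)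
Conditions: Br2, CH2Cl2, 0 °C; then Et3N, 0 °C → rt
Reagents that add atoms: bromine, BrBr
Why: Bromine addition to the enone followed by E1cB loss of HBr with Et3N is the standard α-bromination of cyclic enones, and the mild amine base should leave the β-silyloxy group in place.

Step 4
Reactants: 6 (S)-2-bromo-4-(tert-butyldimethylsilyloxy)-3-methylcyclopent-2-en-1-one; 7 isopropylmagnesium chloride
Product: 8 (1S,4S)-2-bromo-4-(tert-butyldimethylsilyloxy)-3-methyl-1-(propan-2-yl)cyclopent-2-en-1-ol (hydroxyl cis to the silyl ether)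
Conditions: 7, anhydrous CeCl3, THF, −78 °C; aq. NH4Cl
Reagents that add atoms: none
Why: Imamoto organocerium 1,2-addition, in which the weakly basic cerium reagent adds to the carbonyl instead of enolising it (which would expel the silyloxy group) or reducing it, should occur anti to the silyloxy group across the flat ring, so the tertiary hydroxyl ends up cis to the silyl ether.

Step 5
Reactants: 8 (1S,4S)-2-bromo-4-(tert-butyldimethylsilyloxy)-3-methyl-1-(propan-2-yl)cyclopent-2-en-1-ol
Product: 9 triethylsilyl ether of 8, (1S,4S)-2-bromo-4-(tert-butyldimethylsilyloxy)-3-methyl-1-(propan-2-yl)-1-(triethylsilyloxy)cyclopent-2-ene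
Conditions: TESOTf, 2,6-lutidine, CH2Cl2, −78 → 0 °C
Reagents that add atoms: triethylsilyl trifluoromethanesulfonate, CC[Si](CC)(CC)OS(=O)(=O)C(F)(F)F
Why: Silylation of a hindered tertiary alcohol with a silyl triflate and 2,6-lutidine is routine, and the silyl ether keeps the oxygen from trapping the oxyallyl cation and adds bulk to the β face.

Step 6
Reactants: 9 triethylsilyl ether of 8; 10 tributyl(vinyl)stannane
Product: 11 (1S,4S)-4-(tert-butyldimethylsilyloxy)-2-ethenyl-3-methyl-1-(propan-2-yl)-1-(triethylsilyloxy)cyclopent-2-ene (both silyloxy groups β)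
Conditions: Pd(PPh3)4 (10 mol%), CuI (20 mol%), CsF, DMF, 45 °C
Reagents that add atoms: none
Why: Stille coupling of an alkenyl bromide with a vinylstannane under CuI/CsF co-promotion, conditions suited to congested tetrasubstituted bromoalkenes, should form the C5–C6 bond without disturbing the silyl ethers.

Step 7
Reactants: 11 bis-silyl 2-methyl-1-vinylcyclopentene diol; 12 3-chlorobutan-2-one (racemic)
Product: 13 2β-(tert-butyldimethylsilyloxy)-4β-(triethylsilyloxy)dauc-5-en-9-one (C8 epimers)
Conditions: 12 (3 equiv), Et3N (3.5 equiv, slow addition), CF3CH2OH, 0 °C → rt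
Reagents that add atoms: none
Why: Et3N removes an α′-proton of 12 and chloride leaves in the ionising solvent to give the methyl-substituted oxyallyl cation, whose more substituted and more electrophilic terminus C8 is attacked by the unhindered vinyl carbon C7 of 11, after which the enolate carbon C10 closes onto the tertiary end C1 of the allyl cation spanning C6–C5–C1, a stepwise (4+3) cycloaddition that tolerates the twisted diene. The closest known reaction is the (4+3) cycloaddition of oxyallyl cations from α-haloketones under amine/fluoroalcohol conditions with furans, cyclopentadiene and open-chain or semicyclic 1,3-dienes, including diene termini that become quaternary. The seven-membered ring closes by C–C bond formation between C10 and C1, a 7-endo collapse of the enolate onto the allyl cation that leaves C5=C6 inside the new ring. C1 is set by closure on the α face, anti to the neighbouring C2 silyloxy group (the C4 silyloxy group lies on the same β face), so the methyl ends up β, while C8 forms without control and is erased in step 14. The step needs C8-to-C7 and C10-to-C1 regiochemistry and (4+3) instead of (3+2) or ene-type collapse; pairing of the bulkier cation terminus with the unsubstituted vinyl carbon and the greater charge at the tertiary terminus C1 should secure both.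

Step 8
Reactants: 13 2β-(tert-butyldimethylsilyloxy)-4β-(triethylsilyloxy)dauc-5-en-9-one
Product: 14 9,9-(ethylenedioxy)-2β-(tert-butyldimethylsilyloxy)-4β-(triethylsilyloxy)dauc-5-ene
Conditions: (TMSOCH2)2, TMSOTf (5 mol%), CH2Cl2, −78 → −20 °C; pyridine quench
Reagents that add atoms: 1,2-bis(trimethylsilyloxy)ethane, C[Si](C)(C)OCCO[Si](C)(C)C
Why: Noyori ketalisation at low temperature masks the C9 ketone against borane, and the catalytic silyl triflate should leave the silyl ethers and the tertiary allylic C4–O bond intact.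

Step 9
Reactants: 14 9,9-(ethylenedioxy)-2β-(tert-butyldimethylsilyloxy)-4β-(triethylsilyloxy)dauc-5-ene
Product: 16 9,9-(ethylenedioxy)-2β-(tert-butyldimethylsilyloxy)-4β-(triethylsilyloxy)-5α-daucan-6α-ol, via C6 alkylborane 15 (not isolated)
Conditions: BH3·THF, THF, 0 °C → rt; then NaOH, H2O2, 0 °C
Reagents that add atoms: hydrogen peroxide, OO
Why: Hydroboration–oxidation, with syn addition placing boron on the less substituted C6 and hydrogen on C5 from the α face opposite the C1 methyl and the C4 silyloxy group, followed by oxidation with retention, should give the trans-fused 5α-H, 6α-OH arrangement.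

Step 10
Reactants: 17 4-acetoxybenzoic acid
Product: 18 4-acetoxybenzoyl chloride
Conditions: (COCl)2, DMF (cat.), CH2Cl2, 0 °C → rt
Reagents that add atoms: oxalyl chloride, ClC(=O)C(Cl)=O
Why: Acid chloride formation with oxalyl chloride and catalytic DMF (Vilsmeier-type activation) is compatible with the aryl acetate.

Step 11
Reactants: 16 9,9-(ethylenedioxy)-2β-(tert-butyldimethylsilyloxy)-4β-(triethylsilyloxy)-5α-daucan-6α-ol; 18 4-acetoxybenzoyl chloride
Product: 19 6α-(4-acetoxybenzoyloxy)-9,9-(ethylenedioxy)-2β-(tert-butyldimethylsilyloxy)-4β-(triethylsilyloxy)-5α-daucane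
Conditions: 18, pyridine, DMAP (cat.), CH2Cl2, 0 °C → rt
Reagents that add atoms: none
Why: DMAP-catalysed acylation of the secondary C6 alcohol with the preformed acid chloride proceeds with retention at C6, and the reactive chloride outcompetes the aryl acetate as an acyl donor.

Step 12
Reactants: 19 6α-(4-acetoxybenzoyloxy)-9,9-(ethylenedioxy)-2β-(tert-butyldimethylsilyloxy)-4β-(triethylsilyloxy)-5α-daucane
Product: 20 6α-(4-acetoxybenzoyloxy)-2β-(tert-butyldimethylsilyloxy)-4β-(triethylsilyloxy)-5α-daucan-9-one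
Conditions: PPTS, acetone/H2O (10:1), 50 °C
Reagents that add atoms: water, O
Why: Mild acid-catalysed ketal hydrolysis should free the C9 ketone while the secondary TBS ether, the hindered tertiary TES ether and both esters persist.

Step 13
Reactants: 20 6α-(4-acetoxybenzoyloxy)-2β-(tert-butyldimethylsilyloxy)-4β-(triethylsilyloxy)-5α-daucan-9-one
Product: 21 6α-(4-acetoxybenzoyloxy)-2β-(tert-butyldimethylsilyloxy)-4β-(triethylsilyloxy)-9-(trimethylsilyloxy)-5α-dauc-8-ene
Conditions: TMSOTf (1.5 equiv), Et3N, CH2Cl2, 0 °C → rt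
Reagents that add atoms: trimethylsilyl trifluoromethanesulfonate, C[Si](C)(C)OS(=O)(=O)C(F)(F)F
Why: Soft enolisation with a silyl triflate and amine gives the more substituted silyl enol ether towards C8 without a strong base that would attack the esters, and the C10 regioisomer is harmless because the quaternary C1 prevents it from giving an enone.

Step 14
Reactants: 21 6α-(4-acetoxybenzoyloxy)-2β-(tert-butyldimethylsilyloxy)-4β-(triethylsilyloxy)-9-(trimethylsilyloxy)-5α-dauc-8-ene
Product: 22 6α-(4-acetoxybenzoyloxy)-2β-(tert-butyldimethylsilyloxy)-4β-(triethylsilyloxy)-5α-dauc-7-en-9-one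
Conditions: Pd(OAc)2 (1.1 equiv), MeCN, rt
Reagents that add atoms: none
Why: Saegusa–Ito oxidation, in which β-hydride elimination can only involve C7, should give the C7=C8 enone and erase the C8 centre, and the ligand-free zerovalent palladium that precipitates is a poor catalyst for ionising the new allylic ester.

Step 15
Reactants: 22 6α-(4-acetoxybenzoyloxy)-2β-(tert-butyldimethylsilyloxy)-4β-(triethylsilyloxy)-5α-dauc-7-en-9-one
Product: 23 6α-(4-acetoxybenzoyloxy)-2β,4β-dihydroxy-5α-dauc-7-en-9-one
Conditions: HF·pyridine, pyridine, THF, 0 °C → rt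
Reagents that add atoms: none
Why: Buffered fluoride desilylation removes both silyl ethers and should leave the aryl acetate, the benzoate and the γ-acyloxy enone untouched.

Step 16
Reactants: 23 6α-(4-acetoxybenzoyloxy)-2β,4β-dihydroxy-5α-dauc-7-en-9-one
Product: 24 2β-acetoxy-6α-(4-acetoxybenzoyloxy)-4β-hydroxy-5α-dauc-7-en-9-one
Conditions: Ac2O, pyridine, DMAP (cat.), CH2Cl2, 0 °C
Reagents that add atoms: acetic anhydride, CC(=O)OC(C)=O
Why: Acetylation with acetic anhydride and pyridine is selective for the secondary C2 hydroxyl, since the tertiary C4 hydroxyl next to the isopropyl group does not acylate at 0 °C.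

Step 17
Reactants: 24 2β-acetoxy-6α-(4-acetoxybenzoyloxy)-4β-hydroxy-5α-dauc-7-en-9-one
Product: 25 2β-acetoxy-4β-hydroxy-6α-(4-hydroxybenzoyloxy)-5α-dauc-7-en-9-one (target)
Conditions: NH4OAc, MeOH, rt
Reagents that add atoms: none
Why: Chemoselective methanolysis of the phenolic acetate under neutral NH4OAc catalysis relies on aryl acetates being far more labile than the alkyl acetate at C2 and the hindered benzoate at C6.

**Compound list**

1 | (S)-4-(tert-butyldimethylsilyloxy)cyclopent-2-en-1-one | CC(C)(C)[Si](C)(C)O[C@H]1CC(=O)C=C1 | starting material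
2 | methylmagnesium bromide | C[Mg]Br | starting material
3 | (3S,4S)-4-(tert-butyldimethylsilyloxy)-3-methyl-1-(trimethylsilyloxy)cyclopent-1-ene | CC(C)(C)[Si](C)(C)O[C@H]1CC(O[Si](C)(C)C)=C[C@@H]1C | intermediate
4 | (S)-4-(tert-butyldimethylsilyloxy)-3-methylcyclopent-2-en-1-one | CC(C)(C)[Si](C)(C)O[C@H]1CC(=O)C=C1C | intermediate
5 | (4S)-2,3-dibromo-4-(tert-butyldimethylsilyloxy)-3-methylcyclopentan-1-one (C2/C3 diastereomers, not isolated) | CC(C)(C)[Si](C)(C)O[C@H]1CC(=O)C(Br)C1(C)Br | intermediate
6 | (S)-2-bromo-4-(tert-butyldimethylsilyloxy)-3-methylcyclopent-2-en-1-one | CC(C)(C)[Si](C)(C)O[C@H]1CC(=O)C(Br)=C1C | intermediate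
7 | isopropylmagnesium chloride | CC(C)[Mg]Cl | starting material
8 | (1S,4S)-2-bromo-4-(tert-butyldimethylsilyloxy)-3-methyl-1-(propan-2-yl)cyclopent-2-en-1-ol | CC(C)(C)[Si](C)(C)O[C@H]1C[C@](O)(C(C)C)C(Br)=C1C | intermediate
9 | (1S,4S)-2-bromo-4-(tert-butyldimethylsilyloxy)-3-methyl-1-(propan-2-yl)-1-(triethylsilyloxy)cyclopent-2-ene | CC(C)(C)[Si](C)(C)O[C@H]1C[C@](O[Si](CC)(CC)CC)(C(C)C)C(Br)=C1C | intermediate
10 | tributyl(vinyl)stannane | C=C[Sn](CCCC)(CCCC)CCCC | starting material
11 | (1S,4S)-4-(tert-butyldimethylsilyloxy)-2-ethenyl-3-methyl-1-(propan-2-yl)-1-(triethylsilyloxy)cyclopent-2-ene | CC(C)(C)[Si](C)(C)O[C@H]1C[C@](O[Si](CC)(CC)CC)(C(C)C)C(C=C)=C1C | intermediate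
12 | 3-chlorobutan-2-one (racemic) | CC(Cl)C(C)=O | starting material
13 | 2β-(tert-butyldimethylsilyloxy)-4β-(triethylsilyloxy)dauc-5-en-9-one (C8 epimers, 8α-methyl drawn) | CC(C)(C)[Si](C)(C)O[C@H]1C[C@](O[Si](CC)(CC)CC)(C(C)C)C2=CC[C@H](C)C(=O)C[C@]12C | intermediate
14 | 9,9-(ethylenedioxy)-2β-(tert-butyldimethylsilyloxy)-4β-(triethylsilyloxy)dauc-5-ene | CC(C)(C)[Si](C)(C)O[C@H]1C[C@](O[Si](CC)(CC)CC)(C(C)C)C2=CC[C@H](C)C3(OCCO3)C[C@]12C | intermediate
15 | 9,9-(ethylenedioxy)-2β-(tert-butyldimethylsilyloxy)-4β-(triethylsilyloxy)-5α-daucan-6α-ylborane (not isolated) | CC(C)(C)[Si](C)(C)O[C@H]1C[C@](O[Si](CC)(CC)CC)(C(C)C)[C@H]2[C@H](B)C[C@H](C)C3(OCCO3)C[C@]12C | intermediate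
16 | 9,9-(ethylenedioxy)-2β-(tert-butyldimethylsilyloxy)-4β-(triethylsilyloxy)-5α-daucan-6α-ol | CC(C)(C)[Si](C)(C)O[C@H]1C[C@](O[Si](CC)(CC)CC)(C(C)C)[C@H]2[C@H](O)C[C@H](C)C3(OCCO3)C[C@]12C | intermediate
17 | 4-acetoxybenzoic acid | CC(=O)Oc1ccc(cc1)C(O)=O | starting material
18 | 4-acetoxybenzoyl chloride | CC(=O)Oc1ccc(cc1)C(Cl)=O | intermediate
19 | 6α-(4-acetoxybenzoyloxy)-9,9-(ethylenedioxy)-2β-(tert-butyldimethylsilyloxy)-4β-(triethylsilyloxy)-5α-daucane | CC(C)(C)[Si](C)(C)O[C@H]1C[C@](O[Si](CC)(CC)CC)(C(C)C)[C@H]2[C@H](OC(=O)c3ccc(OC(C)=O)cc3)C[C@H](C)C4(OCCO4)C[C@]12C | intermediate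
20 | 6α-(4-acetoxybenzoyloxy)-2β-(tert-butyldimethylsilyloxy)-4β-(triethylsilyloxy)-5α-daucan-9-one | CC(C)(C)[Si](C)(C)O[C@H]1C[C@](O[Si](CC)(CC)CC)(C(C)C)[C@H]2[C@H](OC(=O)c3ccc(OC(C)=O)cc3)C[C@H](C)C(=O)C[C@]12C | intermediate
21 | 6α-(4-acetoxybenzoyloxy)-2β-(tert-butyldimethylsilyloxy)-4β-(triethylsilyloxy)-9-(trimethylsilyloxy)-5α-dauc-8-ene | CC(C)(C)[Si](C)(C)O[C@H]1C[C@](O[Si](CC)(CC)CC)(C(C)C)[C@H]2[C@H](OC(=O)c3ccc(OC(C)=O)cc3)CC(C)=C(O[Si](C)(C)C)C[C@]12C | intermediate
22 | 6α-(4-acetoxybenzoyloxy)-2β-(tert-butyldimethylsilyloxy)-4β-(triethylsilyloxy)-5α-dauc-7-en-9-one | CC(C)(C)[Si](C)(C)O[C@H]1C[C@](O[Si](CC)(CC)CC)(C(C)C)[C@H]2[C@H](OC(=O)c3ccc(OC(C)=O)cc3)C=C(C)C(=O)C[C@]12C | intermediate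
23 | 6α-(4-acetoxybenzoyloxy)-2β,4β-dihydroxy-5α-dauc-7-en-9-one | O[C@H]1C[C@](O)(C(C)C)[C@H]2[C@H](OC(=O)c3ccc(OC(C)=O)cc3)C=C(C)C(=O)C[C@]12C | intermediate
24 | 2β-acetoxy-6α-(4-acetoxybenzoyloxy)-4β-hydroxy-5α-dauc-7-en-9-one | CC(=O)O[C@H]1C[C@](O)(C(C)C)[C@H]2[C@H](OC(=O)c3ccc(OC(C)=O)cc3)C=C(C)C(=O)C[C@]12C | intermediate
25 | 2β-acetoxy-4β-hydroxy-6α-(4-hydroxybenzoyloxy)-5α-dauc-7-en-9-one, (1S,2S,4S,5R,6R) in the numbering used here | CC(=O)O[C@H]1C[C@](O)(C(C)C)[C@H]2[C@H](OC(=O)c3ccc(O)cc3)C=C(C)C(=O)C[C@]12C | target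

**Step count**

Total: 17 steps. Longest linear sequence: 16 steps (1 → 25 through steps 1–9 and 11–17); step 10 is a one-step side branch.

**Steps most likely to fail**

1. Step 7. The oxyallyl cation may be consumed by the solvent before the twisted diene reacts. The first-formed zwitterion may also collapse through oxygen, through C6 ((3+2) products) or by proton loss instead of closing at the hindered C1. Closure may also be incompletely selective for the α face.
Fallback (from 11, back at 13): the same two bonds are made by a rhodium vinylcarbenoid route. Commercial methyl 2-diazo-3-oxobutanoate is O-silylated (TBSOTf, Et3N) to methyl 3-(tert-butyldimethylsilyloxy)-2-diazobut-3-enoate F1. With Rh2(OAc)4, or with Rh2(S-DOSP)4 or its enantiomer for catalyst control of the cyclopropane configuration, the carbenoid should cyclopropanate only the unhindered vinyl group of 11 to give the cis-divinylcyclopropane F2. Warming in toluene should then bring about Cope rearrangement through a boat transition state to the cycloheptadiene silyl enol ether ester F3, with C7–C8 and C1–C10 formed and the ester on C8. Methyl iodide with one equivalent of TBAF at −78 → 0 °C C-methylates the liberated β-keto ester enolate at C8 to the C8-methyl β-keto ester F4. Krapcho demethoxycarbonylation (LiCl, wet DMSO, 140 °C) then gives 13.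

2. Step 9. Borane may add from the β face, or only sluggishly at an alkene flanked by two quaternary carbons, because the C4 isopropyl group sits on the α face; this would give the cis-fused diastereomer.
Fallback (from 14, back at 16): C5 and C6 are set under thermodynamic instead of kinetic control. The hydroboration–oxidation is run without regard to face, so that 16 is accompanied by the cis-fused 5β-H,6β-alcohol F5. The mixture is oxidised with Dess–Martin periodinane to the C6 ketones. The cis-fused 6-ketone F6 is equilibrated at C5 by brief exposure to DBU at 0 °C, kept short to avoid loss of the β-silyloxy group, to the trans-fused 6-ketone F7, in which C6 is no longer cis to the C4 isopropyl group. F7 is reduced by electron transfer (SmI2, H2O, Et3N, THF) to the more stable pseudo-equatorial 6α-alcohol 16, which avoids the syn-axial C1 methyl.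

3. Step 6. Oxidative addition at the tetrasubstituted bromoalkene next to the quaternary silyloxy carbon may be slow, so that protodestannylation or fluoride-induced silyl loss competes.
Fallback (from 6, back at 11): the vinyl group is attached while the bromide is still an activated α-bromoenone. Stille coupling of 6 with 10 (Pd2(dba)3, AsPh3, CuI, NMP, rt) gives the 2-vinyl enone F8. Addition of 7 with CeCl3 as in step 4, anti to the silyloxy group, gives the dienyl carbinol F9. Silylation with TESOTf and 2,6-lutidine returns 11.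

**Further compounds**

F1 | step 7 | methyl 3-(tert-butyldimethylsilyloxy)-2-diazobut-3-enoate | COC(=O)C(=[N+]=[N-])C(=C)O[Si](C)(C)C(C)(C)C
F2 | step 7 | cis-divinylcyclopropane from 11 (cyclopropane on C6/C7, ester and silyloxyvinyl on C8) | CC(C)(C)[Si](C)(C)O[C@H]1C[C@](O[Si](CC)(CC)CC)(C(C)C)C(=C1C)[C@H]2C[C@@]2(C(=O)OC)C(=C)O[Si](C)(C)C(C)(C)C
F3 | step 7 | methyl 2β,9-bis(tert-butyldimethylsilyloxy)-4β-(triethylsilyloxy)-14-nordauca-5,8-diene-8-carboxylate (cycloheptadiene silyl enol ether ester) | CC(C)(C)[Si](C)(C)O[C@H]1C[C@](O[Si](CC)(CC)CC)(C(C)C)C2=CCC(C(=O)OC)=C(O[Si](C)(C)C(C)(C)C)C[C@]12C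
F4 | step 7 | methyl 2β-(tert-butyldimethylsilyloxy)-9-oxo-4β-(triethylsilyloxy)dauc-5-ene-8-carboxylate (C8 epimers) | CC(C)(C)[Si](C)(C)O[C@H]1C[C@](O[Si](CC)(CC)CC)(C(C)C)C2=CCC(C)(C(=O)OC)C(=O)C[C@]12C
F5 | step 9 | 9,9-(ethylenedioxy)-2β-(tert-butyldimethylsilyloxy)-4β-(triethylsilyloxy)-5β-daucan-6β-ol | CC(C)(C)[Si](C)(C)O[C@H]1C[C@](O[Si](CC)(CC)CC)(C(C)C)[C@@H]2[C@@H](O)C[C@H](C)C3(OCCO3)C[C@]12C
F6 | step 9 | 9,9-(ethylenedioxy)-2β-(tert-butyldimethylsilyloxy)-4β-(triethylsilyloxy)-5β-daucan-6-one | CC(C)(C)[Si](C)(C)O[C@H]1C[C@](O[Si](CC)(CC)CC)(C(C)C)[C@@H]2C(=O)C[C@H](C)C3(OCCO3)C[C@]12C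
F7 | step 9 | 9,9-(ethylenedioxy)-2β-(tert-butyldimethylsilyloxy)-4β-(triethylsilyloxy)-5α-daucan-6-one | CC(C)(C)[Si](C)(C)O[C@H]1C[C@](O[Si](CC)(CC)CC)(C(C)C)[C@H]2C(=O)C[C@H](C)C3(OCCO3)C[C@]12C
F8 | step 6 | (S)-4-(tert-butyldimethylsilyloxy)-2-ethenyl-3-methylcyclopent-2-en-1-one | CC(C)(C)[Si](C)(C)O[C@H]1CC(=O)C(C=C)=C1C
F9 | step 6 | (1S,4S)-4-(tert-butyldimethylsilyloxy)-2-ethenyl-3-methyl-1-(propan-2-yl)cyclopent-2-en-1-ol | CC(C)(C)[Si](C)(C)O[C@H]1C[C@](O)(C(C)C)C(C=C)=C1C
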